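Do not take a slowing curve for a dying reaction: ask first where the flask must end, then how fast it gets there.

in all of them: substrate 1.5 M; free catalyst 2.1 mM; second catalyst 150 mM
- teal: partner 0.95 M; temperature 65 °C; run made earlier
- green: partner 2.1 M; temperature 90 °C; run made earlier
- Monday's: partner 1.42 M; temperature 70 °C; time 50 min
- Friday's: partner 1.42 M; temperature 110 °C; time 12 min

| run | time / min | target / % |
|---|---|---|
| teal | 10.0 | 8 |
| teal | 20.0 | 14 |
| teal | 30.0 | 18 |
| teal | 50.0 | 23 |
| teal | 80.0 | 24 |
| teal | 150 | 25 |
| green | 6.00 | 35 |
| green | 15.0 | 34 |
| green | 20.0 | 38 |
| green | 25.0 | 34 |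
| green | 30.0 | 34 |
| green | 40.0 | 29 |

(each reading ± 2 percentage points)

- the flask that ends with the higher amount of target, in percent of the substrate charged, or "neither" when 2 percentage points or less lies between them (Monday's / Friday's / neither)
- final target, as a percentage of the substrate charged, in Monday's
- final target, as a percentage of the substrate charged, in Friday's

Teal looks nearly like Monday's, at 65 °C against 70 °C with the same substrate and catalysts. Yet teal flattens near 25%, although its charge less that target leaves partner. Divide the flat target by what the charges leave, writing [substrate] and [partner] for each charge less the target: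

[target] / ([substrate][partner]) = 0.375 M / (1.12 M × 0.575 M) = 0.580 /M

Call this ratio, target over the two charges each less the target where the curve is flat, the plateau ratio; the usual term is apparent equilibrium constant. Now hold it for Monday's and solve for the target:

0.516 M / (0.984 M × 0.904 M) = 0.580 /M

That is 34.4% of the substrate, more than teal's plateau; this reckoning holds the ratio fixed, and Monday's partner charge is the larger. Teal's reading at 50.0 min stood at 92.0% of its last reading, and Monday's gets 50 min at a higher temperature, so expect Monday's close to 34.4%.

Green reads 34% at 30.0 min, which gives a ratio of 0.324 /M, lower than teal's, in the hotter run at 90 °C. On Friday's charge this ratio gives 25.2%, and Friday's is hotter still, so I hold it below that.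

The forecast says Monday's ends higher, with 32% for Monday's, a little under my figure, and 20% for Friday's, and adds that “Green's late sag hints at slow target loss”.

The flasks give 33.3% for Monday's and 13.9% for Friday's, so Monday's ends higher. Friday's holds 33.5% of side product at 12 min. Work the plateau ratio backwards from Monday's result and it reads 0.541 /M, against the 0.580 /M carried from teal, a gap of 1.1 percentage points in the target.

    substrate + free catalyst → free catalyst + intermediate (k = 65.2 /M/s, Ea = 65.0 kJ/mol)
    partner + second catalyst + intermediate ⇌ second catalyst + target (K = 0.519 /M, k = 0.0226 /M²/s, Ea = 70.0 kJ/mol, ΔH = −10.0 kJ/mol)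
    partner → decomposed reagent (k = 0.00171 /s, Ea = 100 kJ/mol)
    intermediate → side product (k = 7.48 × 10⁻⁴ /s, Ea = 119 kJ/mol)
    (constants at 110 °C)

Read Monday's flask at 80 min instead: the charges and temperature are unchanged, so the plateau ratio again gives 34.4%. The computed value is 34.2%.

The earlier runs and the new flask are calculated for an exercise, noise included.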